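**Plan**
- Retrosynthetic cuts, in order: the O7 MOM and O3 silyl groups; the O1–C2 bond of ring C (back through a para-quinone methide to a benzylic C2–H); the C4–C4a aryl ketone bond; the C2–C1' bond to ring B; the three aryl–prenyl bonds.
- Enabling feature: C2 is benzylic and para to the 4'-OH of ring B, a 2,6-dialkylphenol. Two-electron oxidation of that phenol makes C2 the electrophilic end of a para-quinone methide, six atoms from the ring A oxygen (future O1) and next to C3.
- Forward: ring B (4-iodophenol carrying two prenyl groups) is joined to the C2–C3–C4 chain by opening methyl (R)-glycidate. Ring A (resorcinol carrying one prenyl group) is attached at C4 by aryllithium acylation of a Weinreb amide. Ring C is closed by anodic oxidation, and one acidic deprotection ends the route.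
- Stereochemistry: C3 (R) is the glycidate stereocentre and no bond to it is broken at any stage; C2 (R) is set in the ring closure, trans to C3.

Key step: step 11

Assumption: flavanone numbering (O1, C2, C3, C4, ring A, primed ring B) is also used for open-chain intermediates; prenyl = 3-methylbut-2-en-1-yl, TBS = tert-butyldimethylsilyl, MOM = methoxymethyl.

**Step 1**
Reactants: 1 4-iodophenol; 2 prenyl bromide (1-bromo-3-methylbut-2-ene)
Product: 3 4-iodo-2,6-diprenylphenol
Conditions: NaH (2.2 equiv), 2 (2.2 equiv in total), toluene, rt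
Reagents that add atoms: prenyl bromide (second equivalent), CC(C)=CCBr
Why: Twofold ortho-selective C-alkylation of a sodium phenoxide in a non-polar solvent, where the tight ion pair steers the primary allylic bromide to an ortho carbon (SN2, then rearomatisation), the excess NaH re-forms the phenoxide of the monoprenylphenol and the second equivalent of bromide enters at the remaining ortho carbon, while iodine blocks the para position.

**Step 2**
Reactants: 3 4-iodo-2,6-diprenylphenol
Product: 4 tert-butyl(4-iodo-2,6-diprenylphenoxy)dimethylsilane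
Conditions: TBSCl, imidazole, DMF, rt → 40 °C
Reagents that add atoms: tert-butyldimethylsilyl chloride, CC(C)(C)[Si](C)(C)Cl
Why: Imidazole-mediated silylation of a phenol, which masks the acidic O–H for the organomagnesium chemistry that follows.

**Step 3**
Reactants: 4 tert-butyl(4-iodo-2,6-diprenylphenoxy)dimethylsilane; 5 methyl (R)-oxirane-2-carboxylate (methyl (R)-glycidate)
Product: 7 methyl (R)-3-[4-(TBS-oxy)-3,5-diprenylphenyl]-2-hydroxypropanoate, via arylmagnesium chloride 6 (not isolated)
Conditions: i-PrMgCl·LiCl, THF, rt; then CuI (10 mol%), 5, −40 → −20 °C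
Reagents that add atoms: none
Why: Iodine–magnesium exchange followed by copper-catalysed SN2 opening of the glycidic ester at its unsubstituted terminal carbon; the epoxide stereocentre is not attacked, so it is carried over unchanged as the (R)-α-hydroxy ester carbon that becomes C3.

**Step 4**
Reactants: 7 methyl (R)-3-[4-(TBS-oxy)-3,5-diprenylphenyl]-2-hydroxypropanoate
Product: 8 methyl (R)-2-(TBS-oxy)-3-[4-(TBS-oxy)-3,5-diprenylphenyl]propanoate
Conditions: TBSCl, imidazole, DMAP (cat.), DMF, rt
Reagents that add atoms: tert-butyldimethylsilyl chloride, CC(C)(C)[Si](C)(C)Cl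
Why: Imidazole-mediated silylation of the secondary alcohol, which breaks no bond at the stereocentre and protects O3 up to the last step.

**Step 5**
Reactants: 8 methyl (R)-2-(TBS-oxy)-3-[4-(TBS-oxy)-3,5-diprenylphenyl]propanoate
Product: 9 (R)-2-(TBS-oxy)-3-[4-(TBS-oxy)-3,5-diprenylphenyl]-N-methoxy-N-methylpropanamide
Conditions: MeNH(OMe)·HCl, i-PrMgCl, THF, −20 → 0 °C
Reagents that add atoms: N,O-dimethylhydroxylamine hydrochloride, CNOC.Cl
Why: Direct ester aminolysis by the chloromagnesium amide of N,O-dimethylhydroxylamine (Weinreb amide formation), which at low temperature should convert α-silyloxy esters without epimerisation.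

**Step 6**
Reactants: 10 resorcinol
Product: 11 1,3-bis(methoxymethoxy)benzene
Conditions: MOMCl (2.5 equiv), i-Pr2NEt, CH2Cl2, 0 °C → rt
Reagents that add atoms: chloromethyl methyl ether, COCCl
Why: O-alkylation of both phenols with an α-chloro ether (Williamson-type, one equivalent per hydroxyl), installing the acetal groups that direct both later lithiations.

**Step 7**
Reactants: 11 1,3-bis(methoxymethoxy)benzene; 2 prenyl bromide
Product: 13 1,3-bis(methoxymethoxy)-2-prenylbenzene, via C2-aryllithium 12 (not isolated)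
Conditions: n-BuLi, THF, 0 °C → rt; then CuI (10 mol%), 2, −78 °C → rt
Reagents that add atoms: none
Why: Directed ortho-metalation at the carbon flanked by both OMOM groups, followed by copper-catalysed SN2 allylation with the primary allylic bromide.

**Step 8**
Reactants: 13 1,3-bis(methoxymethoxy)-2-prenylbenzene; 9 (R)-2-(TBS-oxy)-3-[4-(TBS-oxy)-3,5-diprenylphenyl]-N-methoxy-N-methylpropanamide
Product: 15 (R)-1-[2,4-bis(methoxymethoxy)-3-prenylphenyl]-2-(TBS-oxy)-3-[4-(TBS-oxy)-3,5-diprenylphenyl]propan-1-one, via C4-aryllithium 14 (not isolated)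
Conditions: 13 (1.5 equiv), n-BuLi (1.4 equiv), TMEDA, THF, 0 °C; then 9, −78 → 0 °C
Reagents that add atoms: none
Why: A second directed ortho-metalation next to an OMOM group, then Weinreb ketone synthesis, in which the chelated tetrahedral adduct prevents over-addition and keeps the α-stereocentre from enolising until the quench.

**Step 9**
Reactants: 15 (R)-1-[2,4-bis(methoxymethoxy)-3-prenylphenyl]-2-(TBS-oxy)-3-[4-(TBS-oxy)-3,5-diprenylphenyl]propan-1-one
Product: 16 (R)-1-[2,4-bis(methoxymethoxy)-3-prenylphenyl]-2-(TBS-oxy)-3-(4-hydroxy-3,5-diprenylphenyl)propan-1-one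
Conditions: TBAF, AcOH (1:1), THF, 0 °C
Reagents that add atoms: none
Why: Chemoselective fluoride cleavage of an aryl silyl ether beside an alkyl silyl ether (phenoxide is the far better leaving group), buffered with AcOH so that the α-silyloxy ketone does not epimerise.

**Step 10**
Reactants: 16 (R)-1-[2,4-bis(methoxymethoxy)-3-prenylphenyl]-2-(TBS-oxy)-3-(4-hydroxy-3,5-diprenylphenyl)propan-1-one
Product: 17 (R)-2-(TBS-oxy)-1-[2-hydroxy-4-(methoxymethoxy)-3-prenylphenyl]-3-(4-hydroxy-3,5-diprenylphenyl)propan-1-one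
Conditions: MgBr2·OEt2, Et2O/CH2Cl2, 0 °C → rt
Reagents that add atoms: none
Why: Chelation-controlled Lewis-acid cleavage of the MOM ether ortho to the ketone: magnesium bridges the carbonyl and acetal oxygens and bromide attacks the acetal carbon, while the non-chelated 7-O acetal, the silyl ether and the alkenes should stay intact.

**Step 11**
Reactants: 17 (R)-2-(TBS-oxy)-1-[2-hydroxy-4-(methoxymethoxy)-3-prenylphenyl]-3-(4-hydroxy-3,5-diprenylphenyl)propan-1-one
Product: 19 (2R,3R)-3-(TBS-oxy)-2-(4-hydroxy-3,5-diprenylphenyl)-7-(methoxymethoxy)-8-prenylchroman-4-one, via para-quinone methide 18 (not isolated)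
Conditions: graphite anode, Pt cathode, undivided cell, constant current, 2.2 F/mol, n-Bu4NBF4, 2,6-lutidine, CH2Cl2/HFIP (4:1), 0 °C
Reagents that add atoms: none
Why: Two-electron anodic oxidation of the ring B phenol, the only free non-acylated phenol and the most easily oxidised π-system (the prenyl alkenes, the aryl MOM ether and the hydrogen-bonded 2'-hydroxyaryl ketone need higher potentials), gives a phenoxonium ion that loses a C2 proton to 2,6-lutidine and becomes para-quinone methide 18. The 2'-OH of ring A, held close by its hydrogen bond to the ketone, adds to the exocyclic methide carbon in an oxa-1,6-conjugate addition (6-exo-trig) that closes ring C, forms O1–C2 and restores the aromaticity of ring B. The closest known reaction type is the quinone-mediated or anodic conversion of 4-alkylphenols into para-quinone methides with intramolecular oxygen capture, as in the oxidative cyclisation of 2'-hydroxydihydrochalcones to flavanones and of 1-(2-hydroxyphenyl)-3-arylpropanes to flavans. The new C2 stereocentre is governed by C3: in the chair-like transition state the OTBS group and the incoming aryl group should both lie equatorial, and since a 4'-hydroxyflavanone can reopen to the quinone methide any cis isomer should drain to the diequatorial trans-(2R,3R) product, C3 itself not being touched. The step needs para- over ortho-quinone methide formation (the prenyl CH2 groups of ring B are benzylic and allylic), a stop after two electrons and no tautomerisation towards C3; the para carbon carries the highest positive charge of the phenoxonium ion, as in the para-selective side-chain oxidation of 2,4,6-trialkylphenols, a hindered base at 0 °C disfavours the ortho pathway, the charge is limited to 2.2 F/mol, and fast intramolecular capture should keep the quinone methide from tautomerising.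

**Step 12**
Reactants: 19 (2R,3R)-3-(TBS-oxy)-2-(4-hydroxy-3,5-diprenylphenyl)-7-(methoxymethoxy)-8-prenylchroman-4-one
Product: 20 (2R,3R)-3,7-dihydroxy-2-(4-hydroxy-3,5-diprenylphenyl)-8-prenylchroman-4-one (target)
Conditions: HCl (1 M in MeOH), 40 °C
Reagents that add atoms: none
Why: Acid-catalysed transacetalisation of the aryl MOM ether together with methanolysis of the secondary silyl ether, the usual way of unmasking MOM-protected ortho-prenylated flavanones; dilute acid should leave C2, C3 and the prenyl groups unchanged.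

**Compound list**
1 | 4-iodophenol | Oc1ccc(I)cc1 | starting material
2 | prenyl bromide (1-bromo-3-methylbut-2-ene) | CC(C)=CCBr | starting material
3 | 4-iodo-2,6-bis(3-methylbut-2-en-1-yl)phenol | CC(C)=CCc1cc(I)cc(CC=C(C)C)c1O | intermediate
4 | tert-butyl[4-iodo-2,6-bis(3-methylbut-2-en-1-yl)phenoxy]dimethylsilane | CC(C)=CCc1cc(I)cc(CC=C(C)C)c1O[Si](C)(C)C(C)(C)C | intermediate
5 | methyl (R)-oxirane-2-carboxylate | COC(=O)[C@H]1CO1 | starting material
6 | [4-(TBS-oxy)-3,5-diprenylphenyl]magnesium chloride | CC(C)=CCc1cc([Mg]Cl)cc(CC=C(C)C)c1O[Si](C)(C)C(C)(C)C | intermediate (not isolated)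
7 | methyl (R)-3-[4-(TBS-oxy)-3,5-diprenylphenyl]-2-hydroxypropanoate | COC(=O)[C@H](O)Cc1cc(CC=C(C)C)c(O[Si](C)(C)C(C)(C)C)c(CC=C(C)C)c1 | intermediate
8 | methyl (R)-2-(TBS-oxy)-3-[4-(TBS-oxy)-3,5-diprenylphenyl]propanoate | COC(=O)[C@H](O[Si](C)(C)C(C)(C)C)Cc1cc(CC=C(C)C)c(O[Si](C)(C)C(C)(C)C)c(CC=C(C)C)c1 | intermediate
9 | (R)-2-(TBS-oxy)-3-[4-(TBS-oxy)-3,5-diprenylphenyl]-N-methoxy-N-methylpropanamide | CON(C)C(=O)[C@H](O[Si](C)(C)C(C)(C)C)Cc1cc(CC=C(C)C)c(O[Si](C)(C)C(C)(C)C)c(CC=C(C)C)c1 | intermediate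
10 | resorcinol | Oc1cccc(O)c1 | starting material
11 | 1,3-bis(methoxymethoxy)benzene | COCOc1cccc(OCOC)c1 | intermediate
12 | [2,6-bis(methoxymethoxy)phenyl]lithium | COCOc1cccc(OCOC)c1[Li] | intermediate (not isolated)
13 | 1,3-bis(methoxymethoxy)-2-(3-methylbut-2-en-1-yl)benzene | COCOc1cccc(OCOC)c1CC=C(C)C | intermediate
14 | [2,4-bis(methoxymethoxy)-3-(3-methylbut-2-en-1-yl)phenyl]lithium | COCOc1ccc([Li])c(OCOC)c1CC=C(C)C | intermediate (not isolated)
15 | (R)-1-[2,4-bis(methoxymethoxy)-3-prenylphenyl]-2-(TBS-oxy)-3-[4-(TBS-oxy)-3,5-diprenylphenyl]propan-1-one | O=C([C@H](O[Si](C)(C)C(C)(C)C)Cc1cc(CC=C(C)C)c(O[Si](C)(C)C(C)(C)C)c(CC=C(C)C)c1)c1ccc(OCOC)c(CC=C(C)C)c1OCOC | intermediate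
16 | (R)-1-[2,4-bis(methoxymethoxy)-3-prenylphenyl]-2-(TBS-oxy)-3-(4-hydroxy-3,5-diprenylphenyl)propan-1-one | O=C([C@H](O[Si](C)(C)C(C)(C)C)Cc1cc(CC=C(C)C)c(O)c(CC=C(C)C)c1)c1ccc(OCOC)c(CC=C(C)C)c1OCOC | intermediate
17 | (R)-2-(TBS-oxy)-1-[2-hydroxy-4-(methoxymethoxy)-3-prenylphenyl]-3-(4-hydroxy-3,5-diprenylphenyl)propan-1-one | O=C([C@H](O[Si](C)(C)C(C)(C)C)Cc1cc(CC=C(C)C)c(O)c(CC=C(C)C)c1)c1ccc(OCOC)c(CC=C(C)C)c1O | intermediate (key-step precursor)
18 | 4-{(R)-2-(TBS-oxy)-3-[2-hydroxy-4-(methoxymethoxy)-3-prenylphenyl]-3-oxopropylidene}-2,6-diprenylcyclohexa-2,5-dien-1-one | CC(C)=CCC1=CC(=C[C@@H](O[Si](C)(C)C(C)(C)C)C(=O)c2ccc(OCOC)c(CC=C(C)C)c2O)C=C(CC=C(C)C)C1=O | intermediate (not isolated)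
19 | (2R,3R)-3-(TBS-oxy)-2-(4-hydroxy-3,5-diprenylphenyl)-7-(methoxymethoxy)-8-prenylchroman-4-one | O=C1c2ccc(OCOC)c(CC=C(C)C)c2O[C@H](c2cc(CC=C(C)C)c(O)c(CC=C(C)C)c2)[C@H]1O[Si](C)(C)C(C)(C)C | intermediate (key-step product)
20 | (2R,3R)-3,7-dihydroxy-2-[4-hydroxy-3,5-bis(3-methylbut-2-en-1-yl)phenyl]-8-(3-methylbut-2-en-1-yl)chroman-4-one | CC(C)=CCc1cc([C@H]2Oc3c(ccc(O)c3CC=C(C)C)C(=O)[C@@H]2O)cc(CC=C(C)C)c1O | target

**Step count**
Total: 12 steps. Longest linear sequence: 10 steps (steps 1–5 and 8–12, from 4-iodophenol).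

**Steps most likely to fail**

1. Step 11. The phenoxonium ion may lose a proton from a ring B prenyl CH2 instead of C2, giving an ortho-quinone methide that electrocyclises to a 2,2-dimethylchromene. The product phenol may also be oxidised further, or the quinone methide may tautomerise towards C3 and erode its configuration. The fallback forms the same O1–C2 bond from the epoxide oxidation level, with no oxidant near the prenylphenol; it sets out from 3 and 14 and returns at 20. Phenol 3 is converted with MOMCl and NaH into 5-iodo-2-(methoxymethoxy)-1,3-diprenylbenzene F1. Iodine–magnesium exchange with i-PrMgCl·LiCl gives [4-(methoxymethoxy)-3,5-diprenylphenyl]magnesium chloride F2, which DMF formylates to 4-(methoxymethoxy)-3,5-diprenylbenzaldehyde F3. Aryllithium 14 is quenched with N-methoxy-N-methylacetamide to give 1-[2,4-bis(methoxymethoxy)-3-prenylphenyl]ethan-1-one F4. Claisen–Schmidt condensation of F3 with F4 (KOH, EtOH) should give (E)-1-[2,4-bis(methoxymethoxy)-3-prenylphenyl]-3-[4-(methoxymethoxy)-3,5-diprenylphenyl]prop-2-en-1-one F5. Juliá–Colonna epoxidation (poly-L-leucine, urea–hydrogen peroxide, DBU, THF) is nucleophilic and should spare the prenyl alkenes, giving [2,4-bis(methoxymethoxy)-3-prenylphenyl]{(2R,3S)-3-[4-(methoxymethoxy)-3,5-diprenylphenyl]oxiran-2-yl}methanone F6. Methanolic HCl then removes the three MOM groups, opens the epoxide at the benzylic carbon (a para-hydroxybenzyl cation, the protonated quinone methide) and closes ring C to the trans flavanonol 20, with C3 keeping the epoxide α-configuration.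

2. Step 8. Deprotonation at the benzylic and allylic prenyl CH2 between the two OMOM groups may compete with ring lithiation, lowering conversion to the ketone or isomerising the alkene. The fallback generates the same aryllithium by bromine–lithium exchange at −78 °C; it sets out from 11 and returns at 14. NBS in MeCN at 0 °C brominates 11 para to one OMOM group, giving 1-bromo-2,4-bis(methoxymethoxy)benzene F7. Lithium 2,2,6,6-tetramethylpiperidide in THF at −78 °C removes the proton between the two OMOM groups, giving [3-bromo-2,6-bis(methoxymethoxy)phenyl]lithium F8, and copper-catalysed allylation with 2 (CuI, 10 mol%) gives 1-bromo-2,4-bis(methoxymethoxy)-3-prenylbenzene F9. n-BuLi in THF at −78 °C converts F9 into 14, which is treated with amide 9 as in step 8.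

3. Step 12. Acid may cyclise the ortho-prenylphenol units to 2,2-dimethylchromans, or add methanol to the alkenes, before the deactivated 7-O acetal is cleaved. The fallback reroutes the protecting groups so that the last step needs only fluoride; it sets out from 16 and returns at 20. ZnBr2 and n-PrSH in CH2Cl2 at 0 °C cleave both ring A MOM ethers of 16, giving (R)-2-(TBS-oxy)-1-(2,4-dihydroxy-3-prenylphenyl)-3-(4-hydroxy-3,5-diprenylphenyl)propan-1-one F10. TBSCl (1 equiv) and imidazole at 0 °C should silylate the most acidic, non-chelated 4'-OH of ring A (the future O7), giving (R)-2-(TBS-oxy)-1-[2-hydroxy-4-(TBS-oxy)-3-prenylphenyl]-3-(4-hydroxy-3,5-diprenylphenyl)propan-1-one F11. Anodic oxidation under the conditions of step 11 should proceed through the para-quinone methide 4-{(R)-2-(TBS-oxy)-3-[2-hydroxy-4-(TBS-oxy)-3-prenylphenyl]-3-oxopropylidene}-2,6-diprenylcyclohexa-2,5-dien-1-one F12 to (2R,3R)-3,7-bis(TBS-oxy)-2-(4-hydroxy-3,5-diprenylphenyl)-8-prenylchroman-4-one F13. TBAF buffered with AcOH in THF at 0 °C then removes both silyl groups to give 20.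

**Further compounds**
F1 | step 11 | 5-iodo-2-(methoxymethoxy)-1,3-bis(3-methylbut-2-en-1-yl)benzene | COCOc1c(CC=C(C)C)cc(I)cc1CC=C(C)C
F2 | step 11 | [4-(methoxymethoxy)-3,5-bis(3-methylbut-2-en-1-yl)phenyl]magnesium chloride | COCOc1c(CC=C(C)C)cc([Mg]Cl)cc1CC=C(C)C
F3 | step 11 | 4-(methoxymethoxy)-3,5-bis(3-methylbut-2-en-1-yl)benzaldehyde | COCOc1c(CC=C(C)C)cc(C=O)cc1CC=C(C)C
F4 | step 11 | 1-[2,4-bis(methoxymethoxy)-3-(3-methylbut-2-en-1-yl)phenyl]ethan-1-one | CC(=O)c1ccc(OCOC)c(CC=C(C)C)c1OCOC
F5 | step 11 | (E)-1-[2,4-bis(methoxymethoxy)-3-prenylphenyl]-3-[4-(methoxymethoxy)-3,5-diprenylphenyl]prop-2-en-1-one | COCOc1c(CC=C(C)C)cc(/C=C/C(=O)c2ccc(OCOC)c(CC=C(C)C)c2OCOC)cc1CC=C(C)C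
F6 | step 11 | [2,4-bis(methoxymethoxy)-3-prenylphenyl]{(2R,3S)-3-[4-(methoxymethoxy)-3,5-diprenylphenyl]oxiran-2-yl}methanone | O=C([C@@H]1O[C@H]1c2cc(CC=C(C)C)c(OCOC)c(CC=C(C)C)c2)c3ccc(OCOC)c(CC=C(C)C)c3OCOC
F7 | step 8 | 1-bromo-2,4-bis(methoxymethoxy)benzene | COCOc1ccc(Br)c(OCOC)c1
F8 | step 8 | [3-bromo-2,6-bis(methoxymethoxy)phenyl]lithium | COCOc1ccc(Br)c(OCOC)c1[Li]
F9 | step 8 | 1-bromo-2,4-bis(methoxymethoxy)-3-(3-methylbut-2-en-1-yl)benzene | COCOc1ccc(Br)c(OCOC)c1CC=C(C)C
F10 | step 12 | (R)-2-(TBS-oxy)-1-(2,4-dihydroxy-3-prenylphenyl)-3-(4-hydroxy-3,5-diprenylphenyl)propan-1-one | O=C([C@H](O[Si](C)(C)C(C)(C)C)Cc1cc(CC=C(C)C)c(O)c(CC=C(C)C)c1)c1ccc(O)c(CC=C(C)C)c1O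
F11 | step 12 | (R)-2-(TBS-oxy)-1-[2-hydroxy-4-(TBS-oxy)-3-prenylphenyl]-3-(4-hydroxy-3,5-diprenylphenyl)propan-1-one | O=C([C@H](O[Si](C)(C)C(C)(C)C)Cc1cc(CC=C(C)C)c(O)c(CC=C(C)C)c1)c1ccc(O[Si](C)(C)C(C)(C)C)c(CC=C(C)C)c1O
F12 | step 12 | 4-{(R)-2-(TBS-oxy)-3-[2-hydroxy-4-(TBS-oxy)-3-prenylphenyl]-3-oxopropylidene}-2,6-diprenylcyclohexa-2,5-dien-1-one | CC(C)=CCC1=CC(=C[C@@H](O[Si](C)(C)C(C)(C)C)C(=O)c2ccc(O[Si](C)(C)C(C)(C)C)c(CC=C(C)C)c2O)C=C(CC=C(C)C)C1=O
F13 | step 12 | (2R,3R)-3,7-bis(TBS-oxy)-2-(4-hydroxy-3,5-diprenylphenyl)-8-prenylchroman-4-one | O=C1c2ccc(O[Si](C)(C)C(C)(C)C)c(CC=C(C)C)c2O[C@H](c2cc(CC=C(C)C)c(O)c(CC=C(C)C)c2)[C@H]1O[Si](C)(C)C(C)(C)C
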